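**Strategy.** Ring numbering: C1 ketone, C2 methyl-bearing epoxide carbon, C3, C4, C5 (side chain), C6 (acetate). C7 is the exocyclic carbon on C5 and C8 the carbinol carbon. The plan cuts C4–C5 and C1–C6 of the six-membered carbocycle. It exploits the trans C5-branch/C6-OAc pair flanked by oxygenated C1: an acetyl group at C6 serves as masked acetate and as the directing acceptor. One catalytic enantioselective endo Diels–Alder reaction between silyl dienol ether 2 and γ-keto enoate 4 closes the ring, fixes C1, C5 and C6, and leaves C2=C3 for epoxidation. The precursor carries a benzyl ester, removable beside the later acetate.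

Key step: step 3

Assumption: the (R)-catalyst is assigned from the accepted transition-state picture for enones (boron on the ketone lone pair syn to the vinyl group, s-trans enone, α-C–H···O contact, rear face covered by a phenyl group); the sense of induction is to be confirmed on 5, and the (S)-catalyst is equally available.

Step 1
Reactants: 1 tiglic aldehyde
Product: 2 (E)-1-(tert-butyldimethylsilyloxy)-2-methylbuta-1,3-diene
Conditions: TBSOTf, Et3N, Et2O, 0 °C → rt
Reagents that add atoms: tert-butyldimethylsilyl triflate, CC(C)(C)[Si](C)(C)OS(=O)(=O)C(F)(F)F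
Why: Soft vinylogous enolisation, in which O-silylation of the s-trans enal and loss of a γ-proton to Et3N give the silyl dienol ether with oxygen trans to the vinyl group (E).

Step 2
Reactants: 3 (E)-4-oxopent-2-enoic acid
Product: 4 benzyl (E)-4-oxopent-2-enoate
Conditions: BnBr, KHCO3, DMF, rt
Reagents that add atoms: benzyl bromide, BrCc1ccccc1
Why: SN2 O-alkylation of the carboxylate under weakly basic conditions leaves the E-enone untouched, and the benzyl ester stays a weaker Lewis base than the ketone yet can later be cleaved by hydrogenolysis beside a secondary acetate, which a methyl ester could not.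

Step 3
Reactants: 2 (E)-1-(tert-butyldimethylsilyloxy)-2-methylbuta-1,3-diene; 4 benzyl (E)-4-oxopent-2-enoate
Product: 5 benzyl (1R,5S,6S)-6-acetyl-5-(tert-butyldimethylsilyloxy)-4-methylcyclohex-3-ene-1-carboxylate
Conditions: (R)-B-(o-tolyl)oxazaborolidine from (R)-α,α-diphenylprolinol (20 mol %), Tf2NH (18 mol %), 2 (1.5 equiv), CH2Cl2, −78 °C; Et3N quench
Reagents that add atoms: none
Why: The cationic boron Lewis acid binds the ketone oxygen of 4 (more basic than the ester oxygen) and a concerted, asynchronous normal-electron-demand [4+2] cycloaddition follows, the closest known type being the oxazaborolidinium-catalysed enantioselective Diels–Alder reaction of 1-silyloxydienes with doubly activated alkenes. The cyclohexene ring closes in an intermolecular suprafacial–suprafacial 4π+2π mode through the s-cis diene, forming C4–C5 and C1–C6 and leaving C2=C3. The step needs regiocontrol, which the substrates secure because the largest diene HOMO coefficient lies at C4, remote from the silyloxy donor, and the largest LUMO coefficient of bound 4 lies at the carbon β to the ketone (C5). C5 and C6 come out trans because the E-geometry of 4 is conserved, and C1 comes out cis to C6 because the E-configured enol ether oxygen points outward while the activated acetyl group takes the endo position. The absolute configuration of all three centres is set by the catalyst, which holds the s-trans enone against one aryl group so that the diene reaches only the open face. The minor Z-isomer of 2 cannot adopt the s-cis form without strain and remains unchanged.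

Step 4
Reactants: 5 benzyl (1R,5S,6S)-6-acetyl-5-(tert-butyldimethylsilyloxy)-4-methylcyclohex-3-ene-1-carboxylate
Product: 7 benzyl (1S,2S,3S,4R,6S)-3-acetoxy-2-(tert-butyldimethylsilyloxy)-1-methyl-7-oxabicyclo[4.1.0]heptane-4-carboxylate, via epoxy ketone 6 (not isolated)
Conditions: mCPBA, Na2HPO4, CH2Cl2, 0 °C until the alkene is consumed; then urea·H2O2, (CF3CO)2O, 0 °C → rt
Reagents that add atoms: mCPBA, O=C(OO)c1cccc(Cl)c1 (epoxide O); trifluoroperacetic acid, O=C(OO)C(F)(F)F, made in the flask from urea–hydrogen peroxide, NC(N)=O.OO, and trifluoroacetic anhydride, O=C(OC(=O)C(F)(F)F)C(F)(F)F (acetate O)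
Why: Prilezhaev epoxidation then Baeyer–Villiger oxidation, in which mCPBA (not drawn in by a silyl ether) attacks C2=C3 opposite the pseudoaxial C1-OTBS group and so sets C2 and C3 on the face of the C5 ester, and only afterwards is the stronger, hydrogen-bond-seeking trifluoroperacetic acid released, under which secondary C6 migrates in preference to methyl with retention.

Step 5
Reactants: 7 benzyl (1S,2S,3S,4R,6S)-3-acetoxy-2-(tert-butyldimethylsilyloxy)-1-methyl-7-oxabicyclo[4.1.0]heptane-4-carboxylate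
Product: 8 (1S,2S,3S,4R,6S)-3-acetoxy-2-(tert-butyldimethylsilyloxy)-1-methyl-7-oxabicyclo[4.1.0]heptane-4-carboxylic acid
Conditions: H2 (1 atm), Pd/C, EtOAc, rt
Reagents that add atoms: none
Why: Catalytic hydrogenolysis of the benzylic C–O bond, with no alkene left to reduce, an aliphatic epoxide, silyl ether and acetate inert to these conditions, and the acid unable to open the epoxide because both lie on the same ring face.

Step 6
Reactants: 8 (1S,2S,3S,4R,6S)-3-acetoxy-2-(tert-butyldimethylsilyloxy)-1-methyl-7-oxabicyclo[4.1.0]heptane-4-carboxylic acid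
Product: 10 (1S,2S,3S,4R,6S)-4-acetyl-2-(tert-butyldimethylsilyloxy)-1-methyl-7-oxabicyclo[4.1.0]heptan-3-yl acetate, via acid chloride 9 (not isolated)
Conditions: Me2C=C(Cl)NMe2, CH2Cl2, 0 °C → rt; then Me2CuLi (MeLi, CuI), Et2O, −78 °C
Reagents that add atoms: 1-chloro-N,N,2-trimethylprop-1-en-1-amine, CC(C)=C(Cl)N(C)C (Cl of 9); lithium dimethylcuprate, [Li+].C[Cu-]C, made from methyllithium, [Li]C (CH3 of 10)
Why: Neutral acid chloride formation with an α-chloroenamine (no HCl, so the epoxide is safe) followed by the classical ketone synthesis from an acid chloride and a lithium dialkylcuprate, which at −78 °C stops at the ketone and touches neither the acetate nor the hindered epoxide, while C5 keeps its favoured equatorial configuration.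

Step 7
Reactants: 10 (1S,2S,3S,4R,6S)-4-acetyl-2-(tert-butyldimethylsilyloxy)-1-methyl-7-oxabicyclo[4.1.0]heptan-3-yl acetate
Product: 12 (1S,2S,3S,4R,6S)-2-(tert-butyldimethylsilyloxy)-1-methyl-4-[1-(trifluoromethylsulfonyloxy)vinyl]-7-oxabicyclo[4.1.0]heptan-3-yl acetate, via potassium enolate 11 (not isolated)
Conditions: KHMDS (1.05 equiv), THF, −78 °C; then N-(5-chloro-2-pyridyl)triflimide, −78 °C
Reagents that add atoms: potassium hexamethyldisilazide, C[Si](C)(C)[N-][Si](C)(C)C.[K+] (K of 11); N-(5-chloropyridin-2-yl)bis(trifluoromethanesulfonimide), O=S(=O)(N(c1ccc(Cl)cn1)S(=O)(=O)C(F)(F)F)C(F)(F)F (SO2CF3)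
Why: Kinetic enolisation by a hindered amide base removes a methyl proton and not the tertiary C5–H (whose loss would expel the C6 acetate), and fast O-sulfonylation of the terminal enolate at −78 °C gives the 1,1-disubstituted enol triflate.

Step 8
Reactants: 13 4-methylpent-3-en-1-ol
Product: 14 4-methylpent-3-enal
Conditions: DMP, NaHCO3, CH2Cl2, 0 °C; filtered and used at once
Reagents that add atoms: none
Why: Dess–Martin oxidation runs under buffered, near-neutral conditions, so the β,γ-double bond should not move into conjugation before the aldehyde is consumed in step 9.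

Step 9
Reactants: 12 (1S,2S,3S,4R,6S)-2-(tert-butyldimethylsilyloxy)-1-methyl-4-[1-(trifluoromethylsulfonyloxy)vinyl]-7-oxabicyclo[4.1.0]heptan-3-yl acetate; 14 4-methylpent-3-enal
Product: 15 (1S,2S,3S,4S,6S)-2-(tert-butyldimethylsilyloxy)-4-(3-hydroxy-6-methylhepta-1,5-dien-2-yl)-1-methyl-7-oxabicyclo[4.1.0]heptan-3-yl acetate as both C8 epimers
Conditions: CrCl2 (excess), NiCl2 (cat.), DMF, rt
Reagents that add atoms: none
Why: Nozaki–Hiyama–Kishi reaction, in which nickel inserts into the C–OTf bond and the derived alkenylchromium(III) species adds only to the aldehyde without enolising it and tolerates acetate, silyl ether and a non-activated epoxide, C8 being left uncontrolled here and corrected in steps 10 and 11.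

Step 10
Reactants: 15 (1S,2S,3S,4S,6S)-2-(tert-butyldimethylsilyloxy)-4-(3-hydroxy-6-methylhepta-1,5-dien-2-yl)-1-methyl-7-oxabicyclo[4.1.0]heptan-3-yl acetate as both C8 epimers
Product: 16 (1S,2S,3S,4S,6S)-2-(tert-butyldimethylsilyloxy)-1-methyl-4-(6-methyl-3-oxohepta-1,5-dien-2-yl)-7-oxabicyclo[4.1.0]heptan-3-yl acetate
Conditions: DMP, NaHCO3, CH2Cl2, 0 °C
Reagents that add atoms: none
Why: Dess–Martin oxidation merges both allylic alcohol epimers into one α-methylene ketone under buffered conditions that should leave the skipped trisubstituted alkene in place.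

Step 11
Reactants: 16 (1S,2S,3S,4S,6S)-2-(tert-butyldimethylsilyloxy)-1-methyl-4-(6-methyl-3-oxohepta-1,5-dien-2-yl)-7-oxabicyclo[4.1.0]heptan-3-yl acetate
Product: 17 (1S,2S,3S,4S,6S)-2-(tert-butyldimethylsilyloxy)-4-[(3S)-3-hydroxy-6-methylhepta-1,5-dien-2-yl]-1-methyl-7-oxabicyclo[4.1.0]heptan-3-yl acetate
Conditions: (R)-Me-CBS oxazaborolidine (cat.), catecholborane, toluene, −78 °C
Reagents that add atoms: none
Why: Corey–Bakshi–Shibata reduction, in which the α-branched alkenyl group acts as the large and the CH2 group as the small ketone substituent, so the (R)-catalyst directs hydride to the face giving the (S)-carbinol at C8, while catecholborane at −78 °C neither hydroborates the alkenes nor reduces the esters.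

Step 12
Reactants: 17 (1S,2S,3S,4S,6S)-2-(tert-butyldimethylsilyloxy)-4-[(3S)-3-hydroxy-6-methylhepta-1,5-dien-2-yl]-1-methyl-7-oxabicyclo[4.1.0]heptan-3-yl acetate; 18 angelic acid
Product: 20 (3S)-2-[(1S,2S,3S,4S,6S)-3-acetoxy-2-(tert-butyldimethylsilyloxy)-1-methyl-7-oxabicyclo[4.1.0]heptan-4-yl]-6-methylhepta-1,5-dien-3-yl (Z)-2-methylbut-2-enoate, via mixed anhydride 19 (not isolated)
Conditions: 18, 2,4,6-Cl3C6H2COCl, Et3N, toluene, rt; then 17, 80 °C (no DMAP)
Reagents that add atoms: 2,4,6-trichlorobenzoyl chloride, O=C(Cl)c1c(Cl)cc(Cl)cc1Cl (aroyl group of 19 only)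
Why: Yamaguchi-type mixed-anhydride esterification in which the alcohol attacks the less hindered angeloyl carbonyl, the absence of a nucleophilic catalyst avoiding the addition–elimination that turns angelate (Z) into tiglate (E), and C8 being retained because its C–O bond is not broken.

Step 13
Reactants: 20 (3S)-2-[(1S,2S,3S,4S,6S)-3-acetoxy-2-(tert-butyldimethylsilyloxy)-1-methyl-7-oxabicyclo[4.1.0]heptan-4-yl]-6-methylhepta-1,5-dien-3-yl (Z)-2-methylbut-2-enoate
Product: 21 (3S)-2-[(1R,2S,3S,4S,6S)-3-acetoxy-2-hydroxy-1-methyl-7-oxabicyclo[4.1.0]heptan-4-yl]-6-methylhepta-1,5-dien-3-yl (Z)-2-methylbut-2-enoate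
Conditions: HF·pyridine, pyridine, THF, 0 °C → rt
Reagents that add atoms: none
Why: Fluoride-driven Si–O cleavage in a mildly acidic buffered medium forms no alkoxide, which should suppress acetyl transfer from O6 to the cis O1 and Payne rearrangement of the epoxy alcohol.

Step 14
Reactants: 21 (3S)-2-[(1R,2S,3S,4S,6S)-3-acetoxy-2-hydroxy-1-methyl-7-oxabicyclo[4.1.0]heptan-4-yl]-6-methylhepta-1,5-dien-3-yl (Z)-2-methylbut-2-enoate
Product: 22 (3S)-2-[(1S,3S,4S,6S)-3-acetoxy-1-methyl-2-oxo-7-oxabicyclo[4.1.0]heptan-4-yl]-6-methylhepta-1,5-dien-3-yl (Z)-2-methylbut-2-enoate (target)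
Conditions: DMP, NaHCO3, CH2Cl2, 0 °C → rt
Reagents that add atoms: none
Why: Dess–Martin oxidation of the hindered secondary alcohol under non-basic conditions gives the α-acetoxy-α′,β′-epoxy ketone without epimerising C6, whose acetate already sits in the favoured equatorial trans arrangement.

**Compound list**

1 | tiglic aldehyde, (E)-2-methylbut-2-enal | C/C=C(\C)C=O | starting material
2 | (E)-1-(tert-butyldimethylsilyloxy)-2-methylbuta-1,3-diene (O trans to vinyl) | C=C/C(C)=C/O[Si](C)(C)C(C)(C)C | intermediate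
3 | (E)-4-oxopent-2-enoic acid | CC(=O)/C=C/C(=O)O | starting material
4 | benzyl (E)-4-oxopent-2-enoate | CC(=O)/C=C/C(=O)OCc1ccccc1 | intermediate
5 | benzyl (1R,5S,6S)-6-acetyl-5-(tert-butyldimethylsilyloxy)-4-methylcyclohex-3-ene-1-carboxylate (route numbering: C1-OTBS cis to C6-acetyl, C5-ester trans to both) | O=C(OCc1ccccc1)[C@@H]1CC=C(C)[C@@H](O[Si](C)(C)C(C)(C)C)[C@H]1C(C)=O | intermediate
6 | benzyl (1S,2S,3S,4R,6S)-3-acetyl-2-(tert-butyldimethylsilyloxy)-1-methyl-7-oxabicyclo[4.1.0]heptane-4-carboxylate (epoxide on the ester face, anti to OTBS) | O=C(OCc1ccccc1)[C@@H]1C[C@@H]2O[C@]2(C)[C@@H](O[Si](C)(C)C(C)(C)C)[C@H]1C(C)=O | intermediate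
7 | benzyl (1S,2S,3S,4R,6S)-3-acetoxy-2-(tert-butyldimethylsilyloxy)-1-methyl-7-oxabicyclo[4.1.0]heptane-4-carboxylate | O=C(OCc1ccccc1)[C@@H]1C[C@@H]2O[C@]2(C)[C@@H](O[Si](C)(C)C(C)(C)C)[C@H]1OC(C)=O | intermediate
8 | (1S,2S,3S,4R,6S)-3-acetoxy-2-(tert-butyldimethylsilyloxy)-1-methyl-7-oxabicyclo[4.1.0]heptane-4-carboxylic acid | O=C(O)[C@@H]1C[C@@H]2O[C@]2(C)[C@@H](O[Si](C)(C)C(C)(C)C)[C@H]1OC(C)=O | intermediate
9 | acid chloride of 8 | O=C(Cl)[C@@H]1C[C@@H]2O[C@]2(C)[C@@H](O[Si](C)(C)C(C)(C)C)[C@H]1OC(C)=O | intermediate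
10 | (1S,2S,3S,4R,6S)-4-acetyl-2-(tert-butyldimethylsilyloxy)-1-methyl-7-oxabicyclo[4.1.0]heptan-3-yl acetate | CC(=O)[C@@H]1C[C@@H]2O[C@]2(C)[C@@H](O[Si](C)(C)C(C)(C)C)[C@H]1OC(C)=O | intermediate
11 | terminal potassium enolate of 10 | C=C([O-])[C@@H]1C[C@@H]2O[C@]2(C)[C@@H](O[Si](C)(C)C(C)(C)C)[C@H]1OC(C)=O.[K+] | intermediate
12 | (1S,2S,3S,4R,6S)-2-(tert-butyldimethylsilyloxy)-1-methyl-4-[1-(trifluoromethylsulfonyloxy)vinyl]-7-oxabicyclo[4.1.0]heptan-3-yl acetate | C=C(OS(=O)(=O)C(F)(F)F)[C@@H]1C[C@@H]2O[C@]2(C)[C@@H](O[Si](C)(C)C(C)(C)C)[C@H]1OC(C)=O | intermediate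
13 | 4-methylpent-3-en-1-ol | CC(C)=CCCO | starting material
14 | 4-methylpent-3-enal | CC(C)=CCC=O | intermediate
15 | (1S,2S,3S,4S,6S)-2-(tert-butyldimethylsilyloxy)-4-(3-hydroxy-6-methylhepta-1,5-dien-2-yl)-1-methyl-7-oxabicyclo[4.1.0]heptan-3-yl acetate, both C8 epimers | C=C(C(O)CC=C(C)C)[C@@H]1C[C@@H]2O[C@]2(C)[C@@H](O[Si](C)(C)C(C)(C)C)[C@H]1OC(C)=O | intermediate
16 | (1S,2S,3S,4S,6S)-2-(tert-butyldimethylsilyloxy)-1-methyl-4-(6-methyl-3-oxohepta-1,5-dien-2-yl)-7-oxabicyclo[4.1.0]heptan-3-yl acetate | C=C(C(=O)CC=C(C)C)[C@@H]1C[C@@H]2O[C@]2(C)[C@@H](O[Si](C)(C)C(C)(C)C)[C@H]1OC(C)=O | intermediate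
17 | (1S,2S,3S,4S,6S)-2-(tert-butyldimethylsilyloxy)-4-[(3S)-3-hydroxy-6-methylhepta-1,5-dien-2-yl]-1-methyl-7-oxabicyclo[4.1.0]heptan-3-yl acetate | C=C([C@H](CC=C(C)C)O)[C@@H]1C[C@@H]2O[C@]2(C)[C@@H](O[Si](C)(C)C(C)(C)C)[C@H]1OC(C)=O | intermediate
18 | angelic acid, (Z)-2-methylbut-2-enoic acid | C/C=C(/C)C(=O)O | starting material
19 | angelic 2,4,6-trichlorobenzoic anhydride | C/C=C(/C)C(=O)OC(=O)c1c(Cl)cc(Cl)cc1Cl | intermediate
20 | (3S)-2-[(1S,2S,3S,4S,6S)-3-acetoxy-2-(tert-butyldimethylsilyloxy)-1-methyl-7-oxabicyclo[4.1.0]heptan-4-yl]-6-methylhepta-1,5-dien-3-yl (Z)-2-methylbut-2-enoate | C=C([C@H](CC=C(C)C)OC(=O)/C(C)=C\C)[C@@H]1C[C@@H]2O[C@]2(C)[C@@H](O[Si](C)(C)C(C)(C)C)[C@H]1OC(C)=O | intermediate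
21 | (3S)-2-[(1R,2S,3S,4S,6S)-3-acetoxy-2-hydroxy-1-methyl-7-oxabicyclo[4.1.0]heptan-4-yl]-6-methylhepta-1,5-dien-3-yl (Z)-2-methylbut-2-enoate | C=C([C@H](CC=C(C)C)OC(=O)/C(C)=C\C)[C@@H]1C[C@@H]2O[C@]2(C)[C@@H](O)[C@H]1OC(C)=O | intermediate
22 | (3S)-2-[(1S,3S,4S,6S)-3-acetoxy-1-methyl-2-oxo-7-oxabicyclo[4.1.0]heptan-4-yl]-6-methylhepta-1,5-dien-3-yl (Z)-2-methylbut-2-enoate, CNP0150645.2 | C=C([C@H](CC=C(C)C)OC(=O)/C(C)=C\C)[C@@H]1C[C@@H]2O[C@]2(C)C(=O)[C@H]1OC(C)=O | target

**Total step count:** 14.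

**Longest linear sequence:** 12 steps (1 → 2 → 5 → 7 → 8 → 10 → 12 → 15 → 16 → 17 → 20 → 21 → 22).

**Steps most likely to fail**

Step 3. The strongly acidic catalyst may protonate the dienol ether or divert it into Mukaiyama–Michael addition. Partial binding of boron to the ester may erode regio- and endo-control, or enantioface selection may be insufficient. The fallback replaces catalyst control by a covalent resolving ester and sets out from 3.
- Steglich esterification (EDC, DMAP) with (R)-1-phenylethanol gives (R)-1-phenylethyl (E)-4-oxopent-2-enoate F1.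
- Uncatalysed cycloaddition with 2 in toluene at 80 °C, where the ketone is still the stronger director, gives two endo adducts. These are (R)-1-phenylethyl (1R,5S,6S)-6-acetyl-5-(tert-butyldimethylsilyloxy)-4-methylcyclohex-3-ene-1-carboxylate F2 and its ring-antipodal diastereomer, the (1S,5R,6R) ester F3. They are separated by chromatography or crystallisation.
- F2 passes through the conditions of step 4, via the 1-phenylethyl epoxy ketone F4, to the 1-phenylethyl epoxy acetate F5.
- Hydrogenolysis as in step 5 cleaves this benzylic ester, and the route is rejoined at 8.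

Step 4. Facial selectivity in the epoxidation stage may be poor if the silyl ether shields its face less than expected. The fallback swaps steric approach control for stereoelectronic control and sets out from 5.
- NBS in aqueous THF gives benzyl (1R,2S,3S,4R,5R)-2-acetyl-5-bromo-3-(tert-butyldimethylsilyloxy)-4-hydroxy-4-methylcyclohexane-1-carboxylate F6.
- With the C5 and C6 groups equatorial, Markovnikov and trans-diaxial (Fürst–Plattner) opening of the bromonium ion places the C2 hydroxyl axial on the ester face and the C3 bromine axial on the other face.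
- Ag2O in THF closes the ring with inversion at C3.
- The route is rejoined at 6, now isolated, which then receives only the trifluoroperacetic acid stage of step 4.

Step 7. The enolate may equilibrate towards C5 with β-elimination of the acetate, or the acetyl group may transfer to the enolate oxygen. The enolate-free fallback sets out from 10.
- Condensation with 1,2-bis(tert-butyldimethylsilyl)hydrazine (cat. Sc(OTf)3) gives the N-tert-butyldimethylsilyl hydrazone F7.
- Barton vinyl iodide synthesis (I2, 2-tert-butyl-1,1,3,3-tetramethylguanidine, THF, 0 °C) gives (1S,2S,3S,4R,6S)-2-(tert-butyldimethylsilyloxy)-4-(1-iodovinyl)-1-methyl-7-oxabicyclo[4.1.0]heptan-3-yl acetate F8.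
- F8 enters the Ni/Cr coupling of step 9 with 14, and the route is rejoined at 15.

**Further compounds**

F1 | step 3 | (R)-1-phenylethyl (E)-4-oxopent-2-enoate | C[C@@H](OC(=O)/C=C/C(C)=O)c1ccccc1
F2 | step 3 | (R)-1-phenylethyl (1R,5S,6S)-6-acetyl-5-(tert-butyldimethylsilyloxy)-4-methylcyclohex-3-ene-1-carboxylate | C[C@@H](OC(=O)[C@@H]1CC=C(C)[C@@H](O[Si](C)(C)C(C)(C)C)[C@H]1C(C)=O)c1ccccc1
F3 | step 3 | (R)-1-phenylethyl (1S,5R,6R)-6-acetyl-5-(tert-butyldimethylsilyloxy)-4-methylcyclohex-3-ene-1-carboxylate | C[C@@H](OC(=O)[C@H]1CC=C(C)[C@H](O[Si](C)(C)C(C)(C)C)[C@@H]1C(C)=O)c1ccccc1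
F4 | step 3 | (R)-1-phenylethyl (1S,2S,3S,4R,6S)-3-acetyl-2-(tert-butyldimethylsilyloxy)-1-methyl-7-oxabicyclo[4.1.0]heptane-4-carboxylate | C[C@@H](OC(=O)[C@@H]1C[C@@H]2O[C@]2(C)[C@@H](O[Si](C)(C)C(C)(C)C)[C@H]1C(C)=O)c1ccccc1
F5 | step 3 | (R)-1-phenylethyl (1S,2S,3S,4R,6S)-3-acetoxy-2-(tert-butyldimethylsilyloxy)-1-methyl-7-oxabicyclo[4.1.0]heptane-4-carboxylate | C[C@@H](OC(=O)[C@@H]1C[C@@H]2O[C@]2(C)[C@@H](O[Si](C)(C)C(C)(C)C)[C@H]1OC(C)=O)c1ccccc1
F6 | step 4 | benzyl (1R,2S,3S,4R,5R)-2-acetyl-5-bromo-3-(tert-butyldimethylsilyloxy)-4-hydroxy-4-methylcyclohexane-1-carboxylate | O=C(OCc1ccccc1)[C@@H]1C[C@@H](Br)[C@](C)(O)[C@@H](O[Si](C)(C)C(C)(C)C)[C@H]1C(C)=O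
F7 | step 7 | (E)-N-tert-butyldimethylsilyl hydrazone of 10 | C/C(=N\N[Si](C)(C)C(C)(C)C)[C@@H]1C[C@@H]2O[C@]2(C)[C@@H](O[Si](C)(C)C(C)(C)C)[C@H]1OC(C)=O
F8 | step 7 | (1S,2S,3S,4R,6S)-2-(tert-butyldimethylsilyloxy)-4-(1-iodovinyl)-1-methyl-7-oxabicyclo[4.1.0]heptan-3-yl acetate | C=C(I)[C@@H]1C[C@@H]2O[C@]2(C)[C@@H](O[Si](C)(C)C(C)(C)C)[C@H]1OC(C)=O
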